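## Retrosynthetic overview

1. Both indole pyrrole rings are disconnected together: a two-fold Fischer-type indolization of a bis(aryl bromide) core (through in-situ N-aryl hydrazones) with two molecules of 3,3-dimethylpent-4-enal. Each aldehyde supplies C2, C3 and the intact reverse-prenyl group.
2. The dibromide core comes from an E-selective Horner–Wadsworth–Emmons olefination of an α-quaternary aldehyde with diethyl (4-bromobenzyl)phosphonate.
3. The aldehyde comes from a catalytic enantioselective endo Diels–Alder reaction of (E)-1-(4-bromophenyl)-3-methylbutadiene with methacrolein. This sets both stereocentres and replaces the unselective biomimetic diene dimerization.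
4. The diene comes from Wittig methylenation of 4-bromobenzalacetone.
5. Ring order: cyclohexene first (step 2), then the two pyrrole rings together in the last operation (step 5).

Assumption: the SMILES is read as (1R,2R) on the cyclohexene, with the indolyl and indolylvinyl groups cis, and compounds 1, 6 and 8 are bought as catalogue chemicals.

## Route

Step 1
Reactants: 1 (E)-4-(4-bromophenyl)but-3-en-2-one; 2 methyltriphenylphosphonium bromide
Product: 3 1-bromo-4-[(1E)-3-methylbuta-1,3-dien-1-yl]benzene
Conditions: 2 (1.3 equiv), KOtBu (1.25 equiv), THF, 0 °C, then 1, rt, 2 h; store cold and use promptly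
Reagents that add atoms: methyltriphenylphosphonium bromide 2 (gives the CH2 through its ylide), C[P+](c1ccccc1)(c1ccccc1)c1ccccc1.[Br-]
Why: Wittig methylenation in which the non-stabilised ylide adds 1,2 to the enone carbonyl and leaves the existing E-styrenyl double bond untouched, as in the standard preparation of 1-aryl-3-methylbutadienes from benzalacetones.

Step 2
Reactants: 3 1-bromo-4-[(1E)-3-methylbuta-1,3-dien-1-yl]benzene; 4 methacrolein
Product: 5 (1S,2S)-2-(4-bromophenyl)-1,4-dimethylcyclohex-3-ene-1-carbaldehyde (CHO and aryl cis)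
Conditions: (S)-o-tolyl-CBS-oxazaborolidine (20 mol %), Tf2NH (18 mol %), 4 (3 equiv), CH2Cl2, −78 → −40 °C
Reagents that add atoms: methacrolein 4, C=C(C)C=O
Why: Catalytic enantioselective Diels–Alder reaction (Corey cationic oxazaborolidine) in which the 1-aryl and 3-methyl groups both direct the diene CH2 terminus to the enal β-carbon (single "ortho/para" regioisomer), the endo transition state puts CHO cis to the aryl group, and the (S)-catalyst, which holds the s-trans enal over a phenyl ring by B–O and formyl C–H···O contacts, leaves only the Cα-Re face open, so both stereocentres are set as (1S,2S).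

Step 3
Reactants: 5 (1S,2S)-2-(4-bromophenyl)-1,4-dimethylcyclohex-3-ene-1-carbaldehyde; 6 diethyl (4-bromobenzyl)phosphonate
Product: 7 1-bromo-4-[(E)-2-[(1R,2R)-2-(4-bromophenyl)-1,4-dimethylcyclohex-3-en-1-yl]ethenyl]benzene
Conditions: 6 (1.3 equiv), KOtBu (1.3 equiv), THF, 0 °C, then 5, rt → 40 °C
Reagents that add atoms: diethyl (4-bromobenzyl)phosphonate 6, CCOP(=O)(Cc1ccc(Br)cc1)OCC
Why: Horner–Wadsworth–Emmons olefination in which the semi-stabilised benzylic phosphonate anion adds reversibly to the non-enolisable neopentyl aldehyde and collapses to the E-styrene, while neither stereocentre is deprotonated by KOtBu (the descriptors change from S,S to R,R only because CHO becomes a lower-ranked vinyl group).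

Step 4
Reactants: 8 methyl 3,3-dimethylpent-4-enoate
Product: 9 3,3-dimethylpent-4-enal
Conditions: DIBAL-H (1.05 equiv), CH2Cl2, −78 °C; MeOH, aq. Rochelle salt; used as a concentrated solution
Reagents that add atoms: none
Why: Partial ester reduction with DIBAL-H, in which the tetrahedral aluminium hemiacetal is stable at −78 °C and releases the aldehyde only on work-up, the isolated terminal alkene being inert.

Step 5 (key step)
Reactants: 7 1-bromo-4-[(E)-2-[(1R,2R)-2-(4-bromophenyl)-1,4-dimethylcyclohex-3-en-1-yl]ethenyl]benzene; 9 3,3-dimethylpent-4-enal; 10 benzophenone hydrazone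
Product: 13 5-[(E)-2-[(1R,2R)-1,4-dimethyl-2-[3-(2-methylbut-3-en-2-yl)-1H-indol-5-yl]cyclohex-3-en-1-yl]ethenyl]-3-(2-methylbut-3-en-2-yl)-1H-indole (target), via bis(benzophenone hydrazone) 11 (not isolated), via bis(aldehyde hydrazone) 12 (not isolated)
Conditions: 10 (2.2 equiv), Pd(OAc)2 (4 mol %), rac-BINAP (6 mol %), NaOtBu (2.8 equiv), PhMe, 80 °C; then 9 (4 equiv), TsOH·H2O (5 equiv), EtOH, 75 °C, same flask
Reagents that add atoms: benzophenone hydrazone 10 (its NH2 nitrogen becomes each indole N), NN=C(c1ccccc1)c1ccccc1; 3,3-dimethylpent-4-enal 9 (C2, C3 and the reverse-prenyl group of each indole), C=CC(C)(C)CC=O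
Why: Buchwald–Hartwig N-arylation of benzophenone hydrazone at both C–Br bonds, then acid-mediated hydrazone exchange with 9 and a two-fold Fischer indole synthesis ([3,3]-sigmatropic shift of the ene-hydrazine, ring closure, loss of NH3), in which the para-substituted aryl hydrazones can only give 5-substituted indoles, the sole α-CH2 of 9 places the intact CMe2CH=CH2 group on C3 and leaves C2–H, both pyrrole rings close in one operation, and neither stereocentre nor the E-alkene takes part.

## Compound list

1 | (E)-4-(4-bromophenyl)but-3-en-2-one | CC(=O)/C=C/c1ccc(Br)cc1 | starting material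
2 | methyltriphenylphosphonium bromide | C[P+](c1ccccc1)(c1ccccc1)c1ccccc1.[Br-] | starting material
3 | 1-bromo-4-[(1E)-3-methylbuta-1,3-dien-1-yl]benzene | C=C(C)/C=C/c1ccc(Br)cc1 | intermediate
4 | methacrolein (2-methylprop-2-enal) | C=C(C)C=O | starting material
5 | (1S,2S)-2-(4-bromophenyl)-1,4-dimethylcyclohex-3-ene-1-carbaldehyde | O=C[C@@]1(C)CCC(C)=C[C@H]1c1ccc(Br)cc1 | intermediate
6 | diethyl (4-bromobenzyl)phosphonate | CCOP(=O)(Cc1ccc(Br)cc1)OCC | starting material
7 | 1-bromo-4-[(E)-2-[(1R,2R)-2-(4-bromophenyl)-1,4-dimethylcyclohex-3-en-1-yl]ethenyl]benzene | Brc1ccc(/C=C/[C@@]2(C)CCC(C)=C[C@H]2c2ccc(Br)cc2)cc1 | intermediate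
8 | methyl 3,3-dimethylpent-4-enoate | C=CC(C)(C)CC(=O)OC | starting material
9 | 3,3-dimethylpent-4-enal | C=CC(C)(C)CC=O | intermediate
10 | benzophenone hydrazone | NN=C(c1ccccc1)c1ccccc1 | starting material
11 | bis(benzophenone hydrazone): compound 7 with each Br replaced by NH–N=CPh2, (1R,2R), E-alkene | C(=NNc1ccc(/C=C/[C@@]2(C)CCC(C)=C[C@H]2c2ccc(NN=C(c3ccccc3)c3ccccc3)cc2)cc1)(c1ccccc1)c1ccccc1 | intermediate
12 | bis(N-arylhydrazone) of 9: compound 7 with each Br replaced by NH–N=CH–CH2–CMe2–CH=CH2, (1R,2R), E-alkene | C=CC(C)(C)CC=NNc1ccc(/C=C/[C@@]2(C)CCC(C)=C[C@H]2c2ccc(NN=CCC(C)(C)C=C)cc2)cc1 | intermediate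
13 | 5-[(E)-2-[(1R,2R)-1,4-dimethyl-2-[3-(2-methylbut-3-en-2-yl)-1H-indol-5-yl]cyclohex-3-en-1-yl]ethenyl]-3-(2-methylbut-3-en-2-yl)-1H-indole | C=CC(C)(C)c1c[nH]c2ccc(/C=C/[C@@]3(C)CCC(C)=C[C@H]3c3ccc4[nH]cc(C(C)(C)C=C)c4c3)cc12 | target

## Step count and risks

Total step count: 5. Longest linear sequence: 4 (steps 1, 2, 3, 5); step 4 is a one-step side branch.

Steps most likely to fail:

**Step 5 (double amination and double Fischer indolization).** The TsOH stage may shift or cleave the acid-labile 3-(1,1-dimethylallyl) groups, add ethanol across the electron-rich aminostyrene, or move the ring double bond. The fallback closes both indoles under basic conditions. It sets out from 7: Pd-catalysed amination with ammonia (Pd[P(o-tol)3]2/CyPF-tBu, NH3 in dioxane, NaOtBu, 90 °C) gives the bis-aniline 4-[(E)-2-[(1R,2R)-2-(4-aminophenyl)-1,4-dimethylcyclohex-3-en-1-yl]ethenyl]aniline F1. Ortho-iodination of both aniline rings (BnNMe3·ICl2, CaCO3, CH2Cl2/MeOH, 0 °C; alkene attack by the iodinating agent is the weak point of this fallback) gives the bis(2-iodoaniline) 4-[(E)-2-[(1R,2R)-2-(4-amino-3-iodophenyl)-1,4-dimethylcyclohex-3-en-1-yl]ethenyl]-2-iodoaniline F2. Pd-catalysed heteroannulation of both o-iodoaniline units with 9 (Pd(OAc)2, DABCO, DMF, 85 °C; enamine formation, then intramolecular Heck-type closure) forms both indoles at once and comes back to the route at 13.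

**Step 2 (asymmetric Diels–Alder).** The endo:exo ratio with an α-methyl enal, the ee, or cationic polymerisation of the aryl diene may be limiting; a modest ee can be raised by recrystallising 7. The fallback replaces asymmetric catalysis by resolution. It sets out from 3: cycloaddition with 4 under an achiral Lewis acid (EtAlCl2 10 mol %, CH2Cl2, −78 °C) gives the racemic cis-aldehyde rac-2-(4-bromophenyl)-1,4-dimethylcyclohex-3-ene-1-carbaldehyde F3. Condensation with (1R,2R)-N,N'-dimethyl-1,2-diphenylethane-1,2-diamine (4 Å MS, Et2O, rt) gives two diastereomeric imidazolidines, the one from the (1S,2S)-aldehyde F4 and the one from the (1R,2R)-aldehyde F5. They are separated by chromatography or crystallisation, and mild hydrolysis of F4 (aq. HCl/Et2O, 0 °C) comes back to the route at 5.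

**Step 3 (HWE on a neopentyl aldehyde).** Addition to the hindered carbonyl may be slow, or some Z-isomer may form. The fallback builds the styrene by C–C coupling instead. It sets out from 5: Wittig methylenation (ylide from 2 and KOtBu, THF) gives the vinyl compound 1-bromo-4-[(1R,6R)-6-ethenyl-3,6-dimethylcyclohex-2-en-1-yl]benzene F6. A Jeffery-type Heck reaction with 1-bromo-4-iodobenzene (Pd(OAc)2, nBu4NCl, NaHCO3, DMF, 70 °C) reacts only at C–I and gives only the linear E-styrene, coming back to the route at 7.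

## Further compounds

F1 | step 5 | 4-[(E)-2-[(1R,2R)-2-(4-aminophenyl)-1,4-dimethylcyclohex-3-en-1-yl]ethenyl]aniline | Nc1ccc(/C=C/[C@@]2(C)CCC(C)=C[C@H]2c2ccc(N)cc2)cc1
F2 | step 5 | 4-[(E)-2-[(1R,2R)-2-(4-amino-3-iodophenyl)-1,4-dimethylcyclohex-3-en-1-yl]ethenyl]-2-iodoaniline | Nc1ccc(/C=C/[C@@]2(C)CCC(C)=C[C@H]2c2ccc(N)c(I)c2)cc1I
F3 | step 2 | racemic cis-2-(4-bromophenyl)-1,4-dimethylcyclohex-3-ene-1-carbaldehyde (1:1 mixture of enantiomers) | O=C[C@@]1(C)CCC(C)=C[C@H]1c1ccc(Br)cc1.O=C[C@]1(C)CCC(C)=C[C@@H]1c1ccc(Br)cc1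
F4 | step 2 | (4R,5R)-2-[(1S,2S)-2-(4-bromophenyl)-1,4-dimethylcyclohex-3-en-1-yl]-1,3-dimethyl-4,5-diphenylimidazolidine | CN1[C@H](c2ccccc2)[C@H](N(C)C1[C@@]3(C)CCC(C)=C[C@H]3c3ccc(Br)cc3)c2ccccc2
F5 | step 2 | (4R,5R)-2-[(1R,2R)-2-(4-bromophenyl)-1,4-dimethylcyclohex-3-en-1-yl]-1,3-dimethyl-4,5-diphenylimidazolidine | CN1[C@H](c2ccccc2)[C@H](N(C)C1[C@]3(C)CCC(C)=C[C@@H]3c3ccc(Br)cc3)c2ccccc2
F6 | step 3 | 1-bromo-4-[(1R,6R)-6-ethenyl-3,6-dimethylcyclohex-2-en-1-yl]benzene | C=C[C@@]1(C)CCC(C)=C[C@H]1c1ccc(Br)cc1
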